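Assumption: atoms are numbered as in a germacrane (ring C1–C10, lactone carbons C11–C13, ester carbon C14 on C10, C15 on C4); C11 of the phosphono lactones 23, 25, 26 and 27 forms as an epimer mixture that step 15 erases, so it carries no descriptor.

## The problem

Target 29 is a germacranolide. Its ten-membered carbocycle (C1–C10) is trans-fused at C6–C7 to an α-methylene-γ-butyrolactone, with an E-configured C1=C10 enoate in which ring carbons C2 and C9 are cis, an (R)-2-methylbutanoate on C8 and a hydroxymethyl group (C15) on C4. A synthesis must close a medium ring, where entropy and transannular strain oppose every bond-forming event, and must fix four ring stereocentres besides the purchased one in the side chain. C6, C7 and C8 are contiguous and can control one another: a C6 carbinol can direct an epoxide onto C7=C8, and an SN2 event at C7 relays that information. C4 is insulated by the C5 methylene and needs its own absolute control element. The exocyclic methylene lactone is a Michael acceptor that would not survive boranes, palladium hydrides or basic nucleophiles, so it must appear last; the C8 ester sits 1,3 to the C6 oxygen, so a free hydroxyl at either position invites acyl migration or lactone migration from O6 to O8; three esters and an alkenyl iodide exclude strong bases, hydrides and zerovalent metals late on. C7 lies between two oxygen-bearing carbons, the one position of a 2,3-epoxy alcohol that intermolecular organoaluminium nucleophiles avoid, so the C7–C11 bond needs a device that enforces regiochemistry. The ring closure is made possible by the C1–C2 bond: it joins the sp2 carbon C1 of the enoate to a methylene with no functionality, two atoms from C4. A vinyl group on C4 (a latent C2 borane) and an iodide on C1 can therefore be united after every stereocentre and the alkene geometry are in place, with C2 and C9 already cis on the alkene as the ring requires.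

## Retrosynthesis

**29 ⇒ 28 ⇒ 27 (O–Si at C15, then C11=C13).** The silyl ether is cut first and the exocyclic methylene second, the latter back to the α-diethoxyphosphoryl lactone 27 (Horner–Wadsworth–Emmons reaction with formaldehyde). A phosphonate is preferred to carrying the methylene itself, which would compete for 9-BBN and palladium hydrides, and to carrying C11–C13 as an alkyne for a carbonylative lactonisation. The alkyne would have to be placed on C7, the proximal carbon of a 2,3-epoxy alcohol, where alkynylalanes are known to choose the distal carbon. 27 is simpler by one alkene and one free hydroxyl; the forward steps need only carbonate base and fluoride.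

**27 ⇒ 25 (C1–C2).** This is the ring-opening cut. Its neighbours C2–C3 and C3–C4 are sp3–sp3 bonds without any handle. Closing at C1=C10 by olefination would leave the alkene geometry to the ring-forming step. Closing at C6–C7 or C7–C8 would create stereocentres under transannular control. C1–C2 creates no stereocentre and no new geometry. 25 is acyclic in the large ring and carries a terminal alkene and an (E)-β-iodoenoate; the forward reaction needs hydroboration of only the terminal alkene and an intramolecular sp3–sp2 coupling at high dilution.

**25 ⇒ 23 + 24 (C8 O–acyl).** The ester is cut to alcohol 23 and purchased acid 24. It is made after the lactone so that O6 is already tied up and neither acyl nor lactone migration can occur. The forward step is a plain carbodiimide esterification of the only free hydroxyl.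

**23 ⇒ 21 ⇒ 19 + 20 (C7–C11, then the C6 ester).** The lactone C–C bond is cut to the phosphonoacetate 21 of epoxy alcohol 19. The alternative of intermolecular carbon delivery would go to C8, away from the carbinol. The ester tether reverses this: only the 5-exo opening at C7 closes a γ-lactone. The same event inverts C7, frees O8 alone and leaves the phosphonate that later becomes the methylene. The forward reaction needs a stabilised enolate to open a 1,2-disubstituted epoxide intramolecularly.

**19 ⇒ 18 (epoxide oxygen).** The epoxide is cut to the (E)-allylic alcohol 18. Sharpless epoxidation is preferred to peracid or vanadium because the tartrate sets C7 and C8 absolutely, and the erythro isomer it gives is the one whose O6 tether lies anti to the epoxide oxygen. The forward reaction needs the matched tartrate and must leave the terminal and electron-poor alkenes alone.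

**18 ⇒ 10 + 15 (C6–C7).** This is the convergent cut, to aldehyde 10 and alkyne 15 (via the alkenylzinc from hydroboration and boron-to-zinc exchange). A chromium/nickel alkenyl halide coupling is excluded because 15 already holds the C1 iodide. The cut divides the skeleton into a C2–C6 piece with the C4 centre and a C7–C10/C1 piece with the iodoenoate; the forward step must set C6 by catalyst control.

**15 ⇒ 14 ⇒ 13 ⇒ 11 (C10=C1 with iodine).** The iodoenoate is traced to propargylmalonate 11 and iodoform by diiodomethylation, then saponification and decarboxylative elimination. Halogenating a 2-substituted acrylate was rejected because bromine would not spare a vinyl group or alkyne elsewhere; here the iodide is installed on a small fragment and the stable E geometry results.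

**10 ⇒ 9 ⇒ 8 ⇒ 7 ⇒ 4 + 5; 4 ⇒ 1 + 2.** C4–C5 is cut by an Evans alkylation of the but-3-enoyl imide 4 with bromoacetate 5, which sets C4. The vinyl group, C15 and C5–C6 are then all in place, and reduction, silylation and partial reduction give 10. 4 comes from acid 1 and auxiliary 2 through anhydride 3.

## Roads not taken

**Alternative 1:** The cut is C3–C4, made by an Ireland–Claisen rearrangement inside a ring ester that links C15 to the C1 oxygen. In the forward step the silyl ketene acetal rearranges, O–C1 breaks and the carbocyclic C15 acid A1 with a cis C1=C2 alkene results.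
- Merits: a C–C bond and the C4 centre form in the ring-switching event, no palladium is needed, and ring closure is moved to an esterification.
- Weak points for this target: the ten-membered lactone is itself a medium ring. Its enolisation competes with the γ-lactone α-protons. The C4 configuration depends on a chair or boat transition state that the ring dictates. A1 still needs the alkene moved from C1=C2 into conjugation at C1=C10, the C14 ether oxidised to the ester, the C15 acid reduced beside a lactone, and the methylene installed by enolate chemistry.
- Comparison: it is better in forming C4 and the carbocycle together without high-dilution coupling. The chosen plan has no redox or alkene transposition after ring closure, and alkene position and geometry are fixed before it.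

**Alternative 2:** The cuts are C7–C11 and a temporary C8–C11 bond. The tert-butyl diazomalonate A2 of alcohol 18 would give, with Rh2(OAc)4, the cyclopropane-fused lactone A3 by carbene addition to C7=C8. Ring opening at C8 by the carboxylate would then place the ester with inversion.
- Merits: every reaction type is known; the lactone, C7 and (after opening) C8 come from one alkene; it shares 18 with the chosen route.
- Weak points: the carbene must choose C7=C8 over the C4 vinyl group and allylic C–H bonds; facial control rests on C6 alone; an α-branched carboxylate must open a cyclopropane at a secondary carbon; the tert-butyl ester must then be removed and the methylene added; the macrocycle is still to be closed.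
- Comparison: it is equal in step count and better in precedent. The chosen plan offers reagent-controlled epoxide stereochemistry and a mild esterification for the acyl group. The phosphonate version of this chemistry is kept as the fallback for step 12.

**Alternative 3:** The cut is C7–C8. BF3·OEt2 would activate the aldehyde of the seco stannane A4, and the butenolide β-carbon would attack it with loss of tin to give the macrocycle A5.
- Merits: ring closure, two stereocentres and the methylene arise in one operation; the route is short and convergent; the lactone needs no mask.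
- Weak points: the allylstannane is conjugated to the lactone carbonyl and is a poor nucleophile; C7 and C8 would be set relative to C6 only by a medium-ring transition state; the aldehyde of A4 is β,γ-unsaturated and prone to migrate into conjugation; the methylene lactone must then survive the acylation.
- Comparison: it is better in step economy. The chosen plan has all four stereocentres set by reagents before ring closure, and its ring-closing step creates none.

Key step: step 14

## Route

Step 1
Reactants: 1 but-3-enoic acid; 2 (R)-4-benzyloxazolidin-2-one
Product: 4 (R)-4-benzyl-3-(but-3-enoyl)oxazolidin-2-one, via but-3-enoic pivalic anhydride 3 (not isolated)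
Conditions: PivCl, Et3N, THF, −20 °C; then 2, LiCl, −20 °C → rt
Reagents that add atoms: none
Why: Mixed-anhydride N-acylation of the oxazolidinone; the weak base (Et3N with LiCl) attaches the auxiliary without moving the β,γ-alkene into conjugation.

Step 2
Reactants: 4 (R)-4-benzyl-3-(but-3-enoyl)oxazolidin-2-one; 5 tert-butyl bromoacetate
Product: 7 tert-butyl (3R)-3-{[(4R)-4-benzyl-2-oxooxazolidin-3-yl]carbonyl}pent-4-enoate, via sodium dienolate 6 (not isolated)
Conditions: NaN(SiMe3)2, THF, −78 °C; then 5, −78 → −50 °C
Reagents that add atoms: none
Why: Evans alkylation: the chelated (Z)-dienolate 6 reacts at its α-carbon with the activated bromide on the face away from the benzyl group of the (R)-auxiliary, which sets C4 (the 3R centre of 7).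

Step 3
Reactants: 7 tert-butyl (3R)-3-{[(4R)-4-benzyl-2-oxooxazolidin-3-yl]carbonyl}pent-4-enoate
Product: 8 tert-butyl (3R)-3-(hydroxymethyl)pent-4-enoate
Conditions: LiBH4, H2O (1 equiv), Et2O, 0 °C
Reagents that add atoms: none
Why: Reductive removal of the auxiliary: LiBH4 attacks the exocyclic imide carbonyl faster than the tert-butyl ester, giving the C15 alcohol and returning 2; C4 should not epimerise at 0 °C.

Step 4
Reactants: 8 tert-butyl (3R)-3-(hydroxymethyl)pent-4-enoate
Product: 9 tert-butyl (3R)-3-[(tert-butyldimethylsilyloxy)methyl]pent-4-enoate
Conditions: TBSCl, imidazole, DMF, rt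
Reagents that add atoms: tert-butyldimethylsilyl chloride, CC(C)(C)[Si](C)(C)Cl
Why: Standard silylation of a primary alcohol; the TBS ether is chosen to last until the final fluoride treatment.

Step 5
Reactants: 9 tert-butyl (3R)-3-[(tert-butyldimethylsilyloxy)methyl]pent-4-enoate
Product: 10 (3R)-3-[(tert-butyldimethylsilyloxy)methyl]pent-4-enal
Conditions: iBu2AlH, CH2Cl2, −78 °C; aq. potassium sodium tartrate
Reagents that add atoms: none
Why: Partial reduction of an ester: the tetrahedral aluminium alkoxide of the hindered tert-butyl ester is stable at −78 °C and collapses to the aldehyde only on work-up.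

Step 6
Reactants: 11 dimethyl 2-(prop-2-yn-1-yl)malonate
Product: 13 dimethyl 2-(diiodomethyl)-2-(prop-2-yn-1-yl)malonate, via sodium malonate enolate 12 (not isolated)
Conditions: NaH, THF, 0 °C; then CHI3, reflux
Reagents that add atoms: iodoform, IC(I)I
Why: C-alkylation of a malonate enolate by iodoform (diiodomethylation), a known route to α-diiodomethyl malonates; it brings in C1 with its iodine before any other alkene exists.

Step 7
Reactants: 13 dimethyl 2-(diiodomethyl)-2-(prop-2-yn-1-yl)malonate
Product: 14 (2E)-2-(iodomethylidene)pent-4-ynoic acid
Conditions: KOH, EtOH/H2O, 75 °C; then aq. HCl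
Reagents that add atoms: potassium hydroxide, [K+].[OH-]
Why: Saponification followed by Grob-type decarboxylative elimination: a carboxylate and an anti C–I bond leave together to give the β-iodoacrylate; the E isomer (iodine trans to the carboxyl group, cis to C9) is the stable geometry this reaction type delivers.

Step 8
Reactants: 14 (2E)-2-(iodomethylidene)pent-4-ynoic acid
Product: 15 methyl (2E)-2-(iodomethylidene)pent-4-ynoate
Conditions: MeI, K2CO3, DMF, rt
Reagents that add atoms: iodomethane, CI
Why: O-alkylation of the potassium carboxylate; the weak base leaves the alkyne C–H and the alkene geometry untouched.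

Step 9
Reactants: 15 methyl (2E)-2-(iodomethylidene)pent-4-ynoate; 10 (3R)-3-[(tert-butyldimethylsilyloxy)methyl]pent-4-enal
Product: 18 methyl (2E,4E,6R,8R)-8-[(tert-butyldimethylsilyloxy)methyl]-6-hydroxy-2-(iodomethylidene)deca-4,9-dienoate, via alkenyl(dicyclohexyl)borane 16 (not isolated), via alkenyl(methyl)zinc 17 (not isolated)
Conditions: Cy2BH, toluene, 0 °C → rt; Me2Zn, −78 °C; (−)-MIB (5 mol %), then 10, −20 → 0 °C; aq. NH4Cl
Reagents that add atoms: none
Why: Syn, anti-Markovnikov hydroboration of the terminal alkyne and boron-to-zinc exchange give the (E)-alkenylzinc 17, which the (−)-MIB zinc catalyst delivers to the Si face of aldehyde 10, forming C6–C7 and setting C6 as R by catalyst control (C4 is too remote to interfere). The organozinc should not touch the ester or the alkenyl iodide.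

Step 10
Reactants: 18 methyl (2E,4E,6R,8R)-8-[(tert-butyldimethylsilyloxy)methyl]-6-hydroxy-2-(iodomethylidene)deca-4,9-dienoate
Product: 19 (6R,7R,8R)-7,8-epoxide of 18
Conditions: Ti(OiPr)4, D-(−)-DIPT, tBuOOH, 4 Å molecular sieves, CH2Cl2, −20 °C
Reagents that add atoms: tert-butyl hydroperoxide, CC(C)(C)OO
Why: Sharpless asymmetric epoxidation in the matched case: the D-(−)-tartrate catalyst delivers oxygen to the C7=C8 face that gives the (7R,8R)-epoxide erythro to the (6R)-carbinol. Any 6S epimer from step 9 is the slow-reacting partner and stays behind; the terminal and electron-poor alkenes are not allylic to the hydroxyl and should not react.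

Step 11
Reactants: 19 (6R,7R,8R)-7,8-epoxide of 18; 20 diethylphosphonoacetic acid
Product: 21 C6 diethylphosphonoacetate of epoxy alcohol 19
Conditions: DCC, DMAP (cat.), CH2Cl2, 0 °C → rt
Reagents that add atoms: none
Why: Steglich esterification of the secondary alcohol; neutral carbodiimide conditions keep the epoxide intact and attach C11 and C12 together with the phosphonate needed later.

Step 12
Reactants: 21 C6 diethylphosphonoacetate of epoxy alcohol 19
Product: 23 trans-6,12-lactone with 11-diethoxyphosphoryl group and free (8R)-hydroxyl, via lithium phosphonoenolate 22 (not isolated)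
Conditions: LiN(SiMe3)2 (1.0 equiv), THF, −78 → 40 °C; then AcOH
Reagents that add atoms: none
Why: Proposed new method: deprotonation gives the phosphonate-stabilised ester enolate 22, whose carbon attacks C7 of the tethered epoxide in a 5-exo-tet SN2 opening (6-endo attack at C8 would give the less favoured δ-lactone), inverting C7 and releasing the C8 alkoxide, which is quenched by the more acidic C11–H of the product; the erythro arrangement from step 10 places the O6 tether on the face opposite the epoxide oxygen, as backside attack requires, so C6 and C8 are untouched, the trans lactone results and C11 forms as an inconsequential mixture; the closest known reaction types are the intermolecular opening of epoxides by phosphonoacetate anions to give α-phosphono γ-lactones, the intramolecular conjugate addition of ester-tethered phosphonoacetates that closes the same lactones, and the 5-exo attack of O-tethered carbamates at the proximal carbon of 2,3-epoxy alcohols.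

Step 13
Reactants: 23 trans-6,12-lactone with 11-diethoxyphosphoryl group and free (8R)-hydroxyl; 24 (R)-2-methylbutanoic acid
Product: 25 seco (E)-β-iodoenoate: 8-O-[(R)-2-methylbutanoyl] ester of 23
Conditions: EDC·HCl, DMAP, CH2Cl2, 0 °C → rt
Reagents that add atoms: none
Why: Carbodiimide/DMAP esterification of the only free hydroxyl; O6 is locked in the lactone, so no acyl or lactone migration can follow, and the low temperature protects the α-stereocentre of the acid.

Step 14
Reactants: 25 seco (E)-β-iodoenoate: 8-O-[(R)-2-methylbutanoyl] ester of 23
Product: 27 ten-membered carbocycle with 11-phosphono lactone and 15-O-TBS group, via B-alkyl-9-BBN borane 26 (not isolated)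
Conditions: 9-BBN, THF, 0 °C → rt; then slow addition to Pd(dppf)Cl2 (10 mol %), AsPh3, aq. K3PO4, DMF/THF, 50 °C, final 1 mM
Reagents that add atoms: none
Why: 9-BBN adds to the monosubstituted C2=C3 alkene far faster than to the trisubstituted, electron-poor iodoenoate or to any carbonyl group and places boron on C2 (26). Zerovalent palladium inserts into the C1–I bond with retention, the base-activated borate transfers the primary alkyl group, and reductive elimination from the eleven-membered alkyl(alkenyl)palladacycle forms C1–C2. That reductive elimination is the ring-closing event that gives the ten-membered carbocycle 27. The closest known reaction type is the macrocyclic B-alkyl Suzuki–Miyaura coupling of 9-BBN alkylboranes with alkenyl iodides, used here at the lower limit of ring size. No stereocentre is formed: C4, C6, C7 and C8 are spectators and the E geometry of C1=C10 is carried over from 25. The step needs chemoselective hydroboration, secured by the single terminal alkene, and ring closure over intermolecular coupling, secured by slow addition at about 1 mM and helped by the trans lactone, which fixes the C5–C6–C7–C8 turn, and by the cis placement of C9 and iodine on the alkene. The phosphonate keeps C11 inert to the borane and to palladium hydrides, which an exocyclic methylene would not be.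

Step 15
Reactants: 27 ten-membered carbocycle with 11-phosphono lactone and 15-O-TBS group
Product: 28 15-O-TBS ether of the target
Conditions: K2CO3, aq. HCHO (37 %), THF, 0 °C
Reagents that add atoms: formaldehyde, C=O
Why: Horner–Wadsworth–Emmons methylenation of the α-phosphono lactone under mild carbonate conditions; it erases the C11 centre and forms C11=C13 without touching the three esters.

Step 16
Reactants: 28 15-O-TBS ether of the target
Product: 29 target CNP0141952.4
Conditions: HF·pyridine, pyridine, THF, 0 °C → rt
Reagents that add atoms: none
Why: Fluoride cleavage of the primary silyl ether under buffered acidic conditions that α-methylene lactones and esters tolerate.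

## Compound list

1 | but-3-enoic acid | C=CCC(=O)O | starting material
2 | (R)-4-benzyloxazolidin-2-one | O=C1N[C@H](Cc2ccccc2)CO1 | starting material
3 | but-3-enoic pivalic anhydride | C=CCC(=O)OC(=O)C(C)(C)C | intermediate
4 | (R)-4-benzyl-3-(but-3-enoyl)oxazolidin-2-one | C=CCC(=O)N1[C@H](Cc2ccccc2)COC1=O | intermediate
5 | tert-butyl bromoacetate | CC(C)(C)OC(=O)CBr | starting material
6 | sodium (Z)-dienolate of 4 | C=C/C=C(\[O-])N1[C@H](Cc2ccccc2)COC1=O.[Na+] | intermediate
7 | tert-butyl (3R)-3-{[(4R)-4-benzyl-2-oxooxazolidin-3-yl]carbonyl}pent-4-enoate | C=C[C@@H](CC(=O)OC(C)(C)C)C(=O)N1[C@H](Cc2ccccc2)COC1=O | intermediate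
8 | tert-butyl (3R)-3-(hydroxymethyl)pent-4-enoate | C=C[C@@H](CC(=O)OC(C)(C)C)CO | intermediate
9 | tert-butyl (3R)-3-[(tert-butyldimethylsilyloxy)methyl]pent-4-enoate | C=C[C@@H](CC(=O)OC(C)(C)C)CO[Si](C)(C)C(C)(C)C | intermediate
10 | (3R)-3-[(tert-butyldimethylsilyloxy)methyl]pent-4-enal (C2–C6 and C15) | C=C[C@@H](CC=O)CO[Si](C)(C)C(C)(C)C | intermediate
11 | dimethyl 2-(prop-2-yn-1-yl)malonate | C#CCC(C(=O)OC)C(=O)OC | starting material
12 | sodium enolate of 11 | C#CCC(C(=O)OC)=C([O-])OC.[Na+] | intermediate
13 | dimethyl 2-(diiodomethyl)-2-(prop-2-yn-1-yl)malonate | C#CCC(C(I)I)(C(=O)OC)C(=O)OC | intermediate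
14 | (2E)-2-(iodomethylidene)pent-4-ynoic acid | C#CC/C(C(=O)O)=C\I | intermediate
15 | methyl (2E)-2-(iodomethylidene)pent-4-ynoate (C7–C10, C1, C14) | C#CC/C(C(=O)OC)=C\I | intermediate
16 | (E)-alkenyl(dicyclohexyl)borane from 15 (boron on C7) | C1CCCCC1B(C1CCCCC1)/C=C/C/C(C(=O)OC)=C\I | intermediate
17 | (E)-alkenyl(methyl)zinc from 15 (zinc on C7) | C[Zn]/C=C/C/C(C(=O)OC)=C\I | intermediate
18 | methyl (2E,4E,6R,8R)-8-[(tert-butyldimethylsilyloxy)methyl]-6-hydroxy-2-(iodomethylidene)deca-4,9-dienoate (germacrane C6 alcohol, 4R,6R) | C=C[C@H](CO[Si](C)(C)C(C)(C)C)C[C@@H](O)/C=C/C/C(C(=O)OC)=C\I | intermediate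
19 | (6R,7R,8R)-7,8-epoxide of 18 (erythro epoxy alcohol, 4R) | C=C[C@H](CO[Si](C)(C)C(C)(C)C)C[C@@H](O)[C@H]1O[C@@H]1C/C(C(=O)OC)=C\I | intermediate
20 | diethylphosphonoacetic acid | OC(=O)CP(=O)(OCC)OCC | starting material
21 | C6 diethylphosphonoacetate of epoxy alcohol 19 | C=C[C@H](CO[Si](C)(C)C(C)(C)C)C[C@@H](OC(=O)CP(=O)(OCC)OCC)[C@H]1O[C@@H]1C/C(C(=O)OC)=C\I | intermediate
22 | lithium phosphonoenolate of 21 | C=C[C@H](CO[Si](C)(C)C(C)(C)C)C[C@@H](OC([O-])=CP(=O)(OCC)OCC)[C@H]1O[C@@H]1C/C(C(=O)OC)=C\I.[Li+] | intermediate
23 | trans-6,12-lactone (11-diethoxyphosphoryl, C11 epimers) with (2R)-2-[(TBS-oxy)methyl]but-3-enyl on C6 and (1R,3E)-1-hydroxy-4-iodo-3-(methoxycarbonyl)but-3-enyl on C7 | C=C[C@H](CO[Si](C)(C)C(C)(C)C)C[C@H]1OC(=O)C(P(=O)(OCC)OCC)[C@@H]1[C@H](O)C/C(C(=O)OC)=C\I | intermediate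
24 | (R)-2-methylbutanoic acid | CC[C@@H](C)C(=O)O | starting material
25 | seco (E)-β-iodoenoate: 8-O-[(R)-2-methylbutanoyl] ester of 23 (C4 vinyl, C1 iodide) | C=C[C@H](CO[Si](C)(C)C(C)(C)C)C[C@H]1OC(=O)C(P(=O)(OCC)OCC)[C@@H]1[C@H](OC(=O)[C@H](C)CC)C/C(C(=O)OC)=C\I | intermediate
26 | B-alkyl-9-BBN borane of 25 (boron on C2) | B1(CC[C@H](CO[Si](C)(C)C(C)(C)C)C[C@H]2OC(=O)C(P(=O)(OCC)OCC)[C@@H]2[C@H](OC(=O)[C@H](C)CC)C/C(C(=O)OC)=C\I)C2CCCC1CCC2 | intermediate
27 | ten-membered carbocycle, 1(10)E, configured at C4, C6, C7, C8 as in the target, 11-diethoxyphosphoryl lactone, 15-O-TBS | CCOP(=O)(OCC)C1C(=O)O[C@@H]2C[C@@H](CO[Si](C)(C)C(C)(C)C)CC/C=C(/C(=O)OC)C[C@@H](OC(=O)[C@H](C)CC)[C@@H]12 | intermediate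
28 | 15-O-TBS ether of the target | C=C1C(=O)O[C@@H]2C[C@@H](CO[Si](C)(C)C(C)(C)C)CC/C=C(/C(=O)OC)C[C@@H](OC(=O)[C@H](C)CC)[C@@H]12 | intermediate
29 | CNP0141952.4: methyl (1(10)E,4S,6R,7S,8R)-15-hydroxy-8-[(2R)-2-methylbutanoyloxy]germacra-1(10),11(13)-dien-12,6-olid-14-oate | C=C1C(=O)O[C@@H]2C[C@@H](CO)CC/C=C(/C(=O)OC)C[C@@H](OC(=O)[C@H](C)CC)[C@@H]12 | target

## Count and risks

Total: 16 steps. Longest linear sequence: 13 steps (steps 1–5 and 9–16); the iodoenoate branch (steps 6–8) joins at step 9.

**Step 12 (proposed new method).** The stabilised enolate may open the 1,2-disubstituted epoxide too slowly, because the ester must adopt its less stable s-cis rotamer for closure. On warming, the released C8 oxygen could also start lactone migration to O8 or phosphoryl transfer. The fallback uses known chemistry, sets out from 18 and comes back at 25. Steglich esterification of 18 with 20 gives the allylic phosphonoacetate F1. Diazo transfer (4-acetamidobenzenesulfonyl azide, DBU) gives the diazophosphonoacetate F2. Rh2(OAc)4 then closes the lactone by intramolecular cyclopropanation of C7=C8, giving the cyclopropane-fused phosphono lactone F3 with the C5 chain on the convex face. Homoconjugate opening of this doubly activated cyclopropane at C8 by caesium (R)-2-methylbutanoate (from 24 and Cs2CO3, DMF) proceeds with inversion and gives 25 directly, so 19, 21 and 23 are bypassed.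

**Step 14 (key step).** Intermolecular coupling may overtake ring closure at this ring size. The alkylborane may be lost by protodeboronation or β-hydride elimination before transmetalation. The alkenylpalladium intermediate may instead be captured by the phosphonate-stabilised enolate. The fallback sets out from 25 and comes back at 27. Hydroboration with Ipc2BH, then acetaldehyde and KHF2, gives the potassium alkyltrifluoroborate F4, an isolable, monomeric nucleophile that releases the boronic acid slowly. Ring closure with Pd(dppf)Cl2 and Cs2CO3 in THF/H2O then runs under slow-release conditions with no borane excess and no strongly basic phosphate.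

**Step 9.** Facial selectivity may be poor because aldehyde 10 is unbranched at its α-carbon, and methyl transfer from zinc may compete with alkenyl transfer. The fallback sets out from 10 and 15 and comes back at 18. The ligand-free alkenylzinc addition gives 18 together with its C6 epimer F5. Dess–Martin oxidation of the mixture gives the enone F6. Corey–Bakshi–Shibata reduction with the (S)-methyl oxazaborolidine and catecholborane then sets C6 by reagent control and returns 18.

**Step 2.** The dienolate may alkylate at its γ-carbon, or the alkene may slip into conjugation and the C4 configuration be lost, since C4 is both α to the imide and allylic. The fallback sets out from 4-benzyloxazolidin-2-one F10, of the hand appropriate for the (3R) adduct, and comes back at 10. N-acylation of F10 with (E)-4-(tert-butyldimethylsilyloxy)but-2-enoic acid gives the enoyl imide F7. Conjugate addition of the cuprate from CH2=CHMgBr and CuBr·SMe2, anti to the benzyl group in the chelated s-cis imide, gives the adduct F8. LiBH4 gives the alcohol F9, and Dess–Martin oxidation gives 10. In this sequence C4 is never α to a carbonyl group.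

**Step 7.** Hot hydroxide may isomerise the skipped enyne (C9 lies between the alkyne and the new alkene) and erode the alkene geometry. The fallback sets out from 13 and comes back at 15. A Krapcho dealkoxycarbonylation (LiCl, wet DMSO, heat) removes one methyl group by chloride attack under neutral conditions; the carboxylate then fragments as before and 15 forms directly without hydroxide and without step 8. No new compound is made.

## Further compounds

F1 | step 12 | C6 diethylphosphonoacetate of allylic alcohol 18 | C=C[C@H](CO[Si](C)(C)C(C)(C)C)C[C@@H](OC(=O)CP(=O)(OCC)OCC)/C=C/C/C(C(=O)OC)=C\I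
F2 | step 12 | C6 diazo(diethoxyphosphoryl)acetate of 18 | C=C[C@H](CO[Si](C)(C)C(C)(C)C)C[C@@H](OC(=O)C(=[N+]=[N-])P(=O)(OCC)OCC)/C=C/C/C(C(=O)OC)=C\I
F3 | step 12 | cyclopropane-fused 11-phosphono γ-lactone (C7–C8–C11 ring) | CCOP(=O)(OCC)[C@]12C(=O)O[C@H](C[C@H](C=C)CO[Si](C)(C)C(C)(C)C)[C@H]1[C@@H]2C/C(C(=O)OC)=C\I
F4 | step 14 | potassium C2 alkyltrifluoroborate of 25 | [K+].F[B-](F)(F)CC[C@H](CO[Si](C)(C)C(C)(C)C)C[C@H]1OC(=O)C(P(=O)(OCC)OCC)[C@@H]1[C@H](OC(=O)[C@H](C)CC)C/C(C(=O)OC)=C\I
F5 | step 9 | (6S)-epimer of allylic alcohol 18 | C=C[C@H](CO[Si](C)(C)C(C)(C)C)C[C@H](O)/C=C/C/C(C(=O)OC)=C\I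
F6 | step 9 | C6 enone from 18 | C=C[C@H](CO[Si](C)(C)C(C)(C)C)CC(=O)/C=C/C/C(C(=O)OC)=C\I
F7 | step 2 | 4-benzyl-3-[(E)-4-(tert-butyldimethylsilyloxy)but-2-enoyl]oxazolidin-2-one | CC(C)(C)[Si](C)(C)OC/C=C/C(=O)N1C(Cc2ccccc2)COC1=O
F8 | step 2 | 4-benzyl-3-{(3R)-3-[(tert-butyldimethylsilyloxy)methyl]pent-4-enoyl}oxazolidin-2-one | C=C[C@@H](CC(=O)N1C(Cc2ccccc2)COC1=O)CO[Si](C)(C)C(C)(C)C
F9 | step 2 | (3R)-3-[(tert-butyldimethylsilyloxy)methyl]pent-4-en-1-ol | C=C[C@@H](CCO)CO[Si](C)(C)C(C)(C)C
F10 | step 2 | 4-benzyloxazolidin-2-one (one enantiomer; auxiliary stereocentre left unspecified in the SMILES of F7, F8 and F10) | O=C1NC(Cc2ccccc2)CO1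
F0 | step 7 | none | none
A1 | alternative 1 | carbocyclic C15 acid with cis C1=C2 alkene | OC(=O)[C@H]1C/C=C\[C@@H](COCc3ccc(OC)cc3)C[C@@H](O[Si](C)(C)C(C)(C)C)[C@H]2CC(=O)O[C@@H]2C1
A2 | alternative 2 | C6 tert-butyl diazomalonate of allylic alcohol 18 | C=C[C@H](CO[Si](C)(C)C(C)(C)C)C[C@@H](OC(=O)C(=[N+]=[N-])C(=O)OC(C)(C)C)/C=C/C/C(C(=O)OC)=C\I
A3 | alternative 2 | cyclopropane-fused γ-lactone tert-butyl ester | CC(C)(C)OC(=O)[C@]12C(=O)O[C@H](C[C@H](C=C)CO[Si](C)(C)C(C)(C)C)[C@H]1[C@@H]2C/C(C(=O)OC)=C\I
A4 | alternative 3 | seco C8 aldehyde with α-(tributylstannylmethyl)butenolide | O=CC/C(C(=O)OC)=C\CC[C@H](CO[Si](C)(C)C(C)(C)C)C[C@H]1OC(=O)C(C[Sn](CCCC)(CCCC)CCCC)=C1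
A5 | alternative 3 | 8-hydroxy 15-O-TBS macrocyclic α-methylene lactone | C=C1C(=O)O[C@@H]2C[C@@H](CO[Si](C)(C)C(C)(C)C)CC/C=C(/C(=O)OC)C[C@@H](O)[C@@H]12
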